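(The data stem from a simulated flask from invented constants, noise included.)

- Late in the zeta run, I divide the product's gain per hour by the intermediate B standing there and get 0.0919 /h, the leak rate at which intermediate B passes through intermediate C towards product, while the capture agent offers intermediate B a second exit, into trapped intermediate.

| flask | starting material | capture agent | remark | time |
|---|---|---|---|---|
| zeta | 1.1 M | 0.63 M | run made earlier |  |
| grey | 2.1 M | 0.630 M |  | 8.0 h |
| amber | 2.1 M | 0.630 M |  | 15 h |

zeta run (percent of the starting material charged)

| time / h | starting material / % | intermediate B / % | trapped intermediate / % | intermediate C / % | product / % |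
|---|---|---|---|---|---|
| 2.50 | 0 | 36.7 | 18.9 | 2.5 | 2.2 |
| 5.00 | 0.1 | 35.2 | 37.4 | 3.7 | 10.0 |
| 8.00 | 0 | 27.0 | 47.3 | 2.6 | 19.9 |
| 10.0 | 0 | 20.9 | 49.9 | 2.4 | 24.3 |

(each reading ± 0.3 percentage points)

- what was read earlier has a scatter of 0.3 percentage points, one standard deviation

1. which of these there is most of at the end, counted by the starting material in it, grey (product / trapped intermediate / intermediate B / intermediate C)
2. which of these there is most of at the end, counted by the starting material in it, amber (product / trapped intermediate / intermediate B / intermediate C)
3. amount of the one of these that there is most of at the end, in percent of the starting material charged, grey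
4. amount of the one of these that there is most of at the end, in percent of the starting material charged, amber

- The capture agent is the concentration that sets the speed of that second exit, so I divide the gain of trapped intermediate per hour between 2.50 h and 5.00 h in zeta by the intermediate B and the capture agent present, taking one agent per capture, and read a capture constant of 0.643 /M/h.
- With 0.630 M charged, grey and amber start at a capture rate of 0.405 /h, which is the capture constant times the capture agent charged, the share of intermediate B taken per hour at the start, and this starting value is faster than the leak.
- One thing slows it: each capture spends agent, the limiting reagent of capture in grey at 30.0% of the starting material, and with intermediate B at the 36.7% read in zeta, the charge of grey makes the agent fall at 0.495 /h.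
- Over 8.0 h that roughly multiplies the capture rate by 1.90%, bringing it to 0.00770 /h, slower than the leak, so from then on I count on the leak, whose half-life of 7.55 h is close to the grey time; I therefore expect intermediate B to lead in grey and product in amber.
- The forecast gives intermediate B at 37.5% for grey and product at 47% for amber, noting that “the agent is nearly used up by 8 h”.

    starting material → intermediate A (k = 9.20 × 10⁻⁴ /s)
    intermediate A → intermediate B (k = 1.20 × 10⁻⁴ /s)
    intermediate B → intermediate C (k = 2.60 × 10⁻⁵ /s)
    intermediate C → product (k = 2.70 × 10⁻⁴ /s)
    intermediate B + capture agent → trapped intermediate (k = 1.80 × 10⁻⁴ /M/s)

- The flask gives intermediate B at 39.5% in grey and product at 45.1% in amber, and at 8.00 h grey keeps 1.9% of its capture agent, which puts the capture rate at 0.00753 /h. The neighbouring flask with 0.53 M of starting material keeps 49.3% of its capture agent at 8.00 h, so its capture rate is still 0.200 /h, faster than the leak, and there trapped intermediate holds most, at 60.3%.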